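## Retrosynthetic overview

1. The last bonds made are the C3–OH (enolate hydroxylation on the face away from the axial C4a methyl) and the C6 ester (Yamaguchi), starting from dienone alcohol 17. Core atoms are numbered as in naphthalen-2(3H)-one: ring A = C4a, C5, C6, C7, C8, C8a; ring B = C1, C2, C3, C4, C4a, C8a.
2. Ring B is not annulated in its final size. Its C2(=O)–C3–C4–C4a part is carried as a cyclobutanone and its C1=C8a part as a terminal alkyne. Rhodium-catalysed C–C activation inserts the alkyne into the acyl–C4a bond (four- to six-membered ring) and closes ring A (C4a–C8a) in the same step.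
3. The feature that allows this: the enone carbons C1=C8a of ring B lie between the ketone C2 and the quaternary C4a, and the cis C7=C8 alkene of ring A gives a rigid four-atom tether (C5, C6, C7, C8) that holds the alkyne at the bond to be cut.
4. The cyclobutanone comes from a cyclopropanol by an invertive pinacol shift. Its tertiary carbinol and the C5 methyl centre come from one crotylboration of ethyl pyruvate. C6 comes from a reagent-controlled diyne addition and the cis alkene from a zinc semi-reduction.
5. Order of ring formation: cyclopropane, then cyclobutanone, then rings A and B together. The side-chain acid 23 comes from (S)-2-hydroxy-2-methylbutanoic acid by a vinylogous Horner–Wadsworth–Emmons reaction.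

Key step: step 10

Assumption: in the chair transition state of step 1 the ester group of the keto ester lies equatorial and the ketone methyl axial; if the opposite holds, the (Z)-isomer of 2 is used and nothing else changes.

## Route

Step 1
Reactants: 1 ethyl pyruvate; 2 2-[(2E)-but-2-en-1-yl]-4,4,5,5-tetramethyl-1,3,2-dioxaborolane
Product: 3 ethyl (2S,3S)-2-hydroxy-2,3-dimethylpent-4-enoate
Conditions: 2 (1.5 equiv), 3,3'-Br2-BINOL (15 mol %, Si-face-selective enantiomer), toluene/PhCF3, −35 °C to rt; aq. NaHCO3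
Reagents that add atoms: none
Why: Catalytic asymmetric crotylboration of a ketone through a closed chair (Zimmerman–Traxler) transition state, in which the (E)-geometry of 2 should place the new methyl group anti to the tertiary hydroxyl and the boron-bound chiral diol should direct the crotyl group to the Si face of the activated keto group, so that C2 and C3 (later C4a and C5) are set in one event.

Step 2
Reactants: 3 ethyl (2S,3S)-2-hydroxy-2,3-dimethylpent-4-enoate
Product: 4 1-[(2S,3S)-2-hydroxy-3-methylpent-4-en-2-yl]cyclopropan-1-ol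
Conditions: EtMgBr (4 equiv), Ti(OiPr)4 (1.0 equiv), THF/Et2O, 0 °C to rt; aq. NH4Cl
Reagents that add atoms: ethylmagnesium bromide, CC[Mg]Br
Why: Kulinkovich cyclopropanation, in which the titanacyclopropane made from EtMgBr and Ti(OiPr)4 should add twice to the ester carbonyl and give the cyclopropanol without touching the two stereocentres or the distal vinyl group.

Step 3
Reactants: 4 1-[(2S,3S)-2-hydroxy-3-methylpent-4-en-2-yl]cyclopropan-1-ol
Product: 5 (2R)-2-[(2S)-but-3-en-2-yl]-2-methylcyclobutan-1-one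
Conditions: TsOH·H2O (10 mol %), CH2Cl2, 0 °C
Reagents that add atoms: none
Why: Pinacol-type ring expansion of a 1-(1-hydroxyalkyl)cyclopropanol, in which the acid ionises the tertiary carbinol while an antiperiplanar cyclopropane bond migrates to it with inversion and the cyclopropanol oxygen becomes the ketone, so that the (S)-carbinol should be relayed into the (R)-quaternary carbon (its fidelity at a tertiary centre is an extrapolation from secondary carbinols).

Step 4
Reactants: 5 (2R)-2-[(2S)-but-3-en-2-yl]-2-methylcyclobutan-1-one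
Product: 7 (2R)-2-[(1R)-1-methyl-2-oxocyclobutyl]propanal, via the secondary ozonide 6 (not isolated)
Conditions: O3, CH2Cl2, −78 °C; Me2S, −78 °C to rt
Reagents that add atoms: ozone, [O-][O+]=O
Why: Ozonolysis with reductive work-up should cleave the only alkene to the aldehyde and leave the ketone and both stereocentres untouched, the alpha-branched aldehyde being used at once to avoid epimerisation.

Step 5
Reactants: 8 1,4-bis(trimethylsilyl)buta-1,3-diyne
Product: 10 buta-1,3-diyn-1-yl(trimethyl)silane, via lithium (trimethylsilyl)butadiynide 9 (not isolated)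
Conditions: MeLi·LiBr (1.0 equiv), Et2O, rt; H2O; used as a dried solution
Reagents that add atoms: none
Why: Mono-desilylation of the bis-silyl diyne by one equivalent of MeLi·LiBr, a standard selective C–Si cleavage, should give after protonation the terminal diyne.

Step 6
Reactants: 7 (2R)-2-[(1R)-1-methyl-2-oxocyclobutyl]propanal; 10 buta-1,3-diyn-1-yl(trimethyl)silane
Product: 12 (2R)-2-[(2R,3R)-3-hydroxy-7-(trimethylsilyl)hepta-4,6-diyn-2-yl]-2-methylcyclobutan-1-one, via methylzinc (trimethylsilyl)butadiynide 11 (not isolated)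
Conditions: 10 (2.5 equiv), Me2Zn (2.8 equiv), ProPhenol ligand (20 mol %, Si-face-selective enantiomer), Ph3P=O (40 mol %), toluene, 4 °C; H2O
Reagents that add atoms: none
Why: Catalytic asymmetric alkynylation of an aldehyde by a zinc acetylide under a dinuclear zinc–ProPhenol catalyst, which should direct the diynyl group to the Si face of the aldehyde (reagent control against the weak Felkin bias of the alpha-methyl centre) while the alkynylzinc does not add to the hindered ketone.

Step 7
Reactants: 12 (2R)-2-[(2R,3R)-3-hydroxy-7-(trimethylsilyl)hepta-4,6-diyn-2-yl]-2-methylcyclobutan-1-one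
Product: 13 (2R)-2-[(2R,3S,4Z)-3-hydroxy-7-(trimethylsilyl)hept-4-en-6-yn-2-yl]-2-methylcyclobutan-1-one
Conditions: Zn dust activated with Cu(OAc)2 and AgNO3, MeOH/H2O 1:1, 40 °C
Reagents that add atoms: none
Why: Reduction with activated zinc (Boland type) should deliver two hydrogens cis to the conjugated triple bond next to the free carbinol, while the silyl-capped triple bond is not reduced, so that the (Z)-enyne forms.

Step 8
Reactants: 13 (2R)-2-[(2R,3S,4Z)-3-hydroxy-7-(trimethylsilyl)hept-4-en-6-yn-2-yl]-2-methylcyclobutan-1-one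
Product: 14 (2R)-2-[(2R,3S,4Z)-3-hydroxyhept-4-en-6-yn-2-yl]-2-methylcyclobutan-1-one
Conditions: K2CO3 (20 mol %), MeOH, rt
Reagents that add atoms: none
Why: Carbonate-catalysed methanolysis of the alkynyl C–Si bond should free the terminal alkyne without affecting the quaternary centre or the cis alkene.

Step 9
Reactants: 14 (2R)-2-[(2R,3S,4Z)-3-hydroxyhept-4-en-6-yn-2-yl]-2-methylcyclobutan-1-one
Product: 15 (2R)-2-methyl-2-[(2R,3S,4Z)-3-(triethylsilyloxy)hept-4-en-6-yn-2-yl]cyclobutan-1-one
Conditions: TESCl, imidazole, DMAP (cat.), CH2Cl2, 0 °C to rt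
Reagents that add atoms: chlorotriethylsilane, CC[Si](Cl)(CC)CC
Why: Silylation of the secondary alcohol should trap the open hydroxy ketone, which may equilibrate with its five-membered hemiketal, and mask the allylic oxygen for the metal-catalysed step.

Step 10
Reactants: 15 (2R)-2-methyl-2-[(2R,3S,4Z)-3-(triethylsilyloxy)hept-4-en-6-yn-2-yl]cyclobutan-1-one
Product: 16 (4aR,5R,6S)-4a,5-dimethyl-6-(triethylsilyloxy)-4,4a,5,6-tetrahydronaphthalen-2(3H)-one
Conditions: [Rh(C2H4)2Cl]2 (5 mol %), P[3,5-(CF3)2C6H3]3 (20 mol %), 1,4-dioxane, 130 °C, sealed tube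
Reagents that add atoms: none
Why: Monovalent rhodium, held by the tethered alkyne, should add oxidatively into the acyl–C(quaternary) bond of the strained cyclobutanone (C2–C4a in the numbering of the product), the alkyne then inserts into the Rh–acyl bond, and C(sp3)–C(sp2) reductive elimination joins C4a to C8a. The closest known reaction type is the rhodium-catalysed intramolecular carboacylation ("cut-and-sew") of cyclobutanones that carry an alkyne tether at the alpha carbon, which gives cyclohexenone-fused rings. Ring B arises by two-carbon ring expansion of the four-membered ketone (insertion of C1≡C8a into the C2–C4a bond), and ring A closes in the same catalytic cycle as a six-membered ring by the C4a–C8a reductive elimination. No stereocentre is created: C5 and C6 are spectators, and C4a should be transferred with retention because oxidative addition and reductive elimination both proceed with retention at that carbon. The step needs site selectivity for the hindered proximal C–C bond over the distal acyl–CH2 bond and chemoselectivity against decarbonylation; the cis C7=C8 alkene, which places the alkyne next to the ketone, and the electron-poor phosphine are meant to secure them. The product is the linearly conjugated dienone of the target with every ring carbon in place.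

Step 11
Reactants: 16 (4aR,5R,6S)-4a,5-dimethyl-6-(triethylsilyloxy)-4,4a,5,6-tetrahydronaphthalen-2(3H)-one
Product: 17 (4aR,5R,6S)-6-hydroxy-4a,5-dimethyl-4,4a,5,6-tetrahydronaphthalen-2(3H)-one
Conditions: PPTS (cat.), MeOH, 0 °C to rt
Reagents that add atoms: none
Why: Mild acid-catalysed methanolysis should remove the triethylsilyl ether without ionising the allylic C–O bond or moving the dienone.

Step 12
Reactants: 18 (2S)-2-hydroxy-2-methylbutanoic acid
Product: 19 (2S)-2-methylbutane-1,2-diol
Conditions: LiAlH4, THF, 0 °C to reflux; H2O, aq. NaOH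
Reagents that add atoms: none
Why: Hydride reduction of the carboxylic acid to the primary alcohol does not touch the tertiary carbinol stereocentre, which is bought with the starting material.

Step 13
Reactants: 19 (2S)-2-methylbutane-1,2-diol
Product: 20 (2S)-2-hydroxy-2-methylbutanal
Conditions: SO3·pyridine, DMSO, Et3N, CH2Cl2, 0 °C
Reagents that add atoms: none
Why: Parikh–Doering oxidation (activated DMSO) should convert only the primary alcohol to the aldehyde and cannot cleave the 1,2-diol.

Step 14
Reactants: 20 (2S)-2-hydroxy-2-methylbutanal; 21 ethyl (2E)-4-(diethoxyphosphoryl)but-2-enoate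
Product: 22 ethyl (2E,4E,6S)-6-hydroxy-6-methylocta-2,4-dienoate
Conditions: 21, LiOH·H2O, 4 Å molecular sieves, THF, reflux
Reagents that add atoms: none
Why: Vinylogous Horner–Wadsworth–Emmons olefination with the stabilised crotonate phosphonate should give the (2E,4E)-dienoate under thermodynamic control and tolerate the free tertiary hydroxyl.

Step 15
Reactants: 22 ethyl (2E,4E,6S)-6-hydroxy-6-methylocta-2,4-dienoate
Product: 23 (2E,4E,6S)-6-hydroxy-6-methylocta-2,4-dienoic acid
Conditions: LiOH, THF/MeOH/H2O, rt; aq. HCl to pH 3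
Reagents that add atoms: lithium hydroxide, [Li+].[OH-]
Why: Saponification of the ethyl ester, the tertiary alcohol and the diene being inert to hydroxide at room temperature.

Step 16
Reactants: 17 (4aR,5R,6S)-6-hydroxy-4a,5-dimethyl-4,4a,5,6-tetrahydronaphthalen-2(3H)-one; 23 (2E,4E,6S)-6-hydroxy-6-methylocta-2,4-dienoic acid
Product: 25 (1R,2S,8aR)-1,8a-dimethyl-6-oxo-1,2,6,7,8,8a-hexahydronaphthalen-2-yl (2E,4E,6S)-6-hydroxy-6-methylocta-2,4-dienoate, via the mixed anhydride 24 (not isolated)
Conditions: 23, 2,4,6-Cl3C6H2COCl, Et3N, THF, rt; then 17, DMAP, toluene, rt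
Reagents that add atoms: none
Why: Yamaguchi esterification, in which the mixed anhydride should acylate the hindered secondary allylic alcohol under DMAP catalysis with retention at C6, the tertiary hydroxyl of the acid being too hindered to compete.

Step 17
Reactants: 25 (1R,2S,8aR)-1,8a-dimethyl-6-oxo-1,2,6,7,8,8a-hexahydronaphthalen-2-yl (2E,4E,6S)-6-hydroxy-6-methylocta-2,4-dienoate
Product: 27 (1R,2S,7R,8aR)-7-hydroxy-1,8a-dimethyl-6-oxo-1,2,6,7,8,8a-hexahydronaphthalen-2-yl (2E,4E,6S)-6-hydroxy-6-methylocta-2,4-dienoate, via the dipotassium enolate 26 (not isolated)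
Conditions: KN(SiMe3)2 (2.3 equiv), THF, −78 °C; 3-phenyl-2-(phenylsulfonyl)oxaziridine, −78 °C; AcOH
Reagents that add atoms: 3-phenyl-2-(phenylsulfonyl)oxaziridine, O=S(=O)(c1ccccc1)N1OC1c1ccccc1
Why: Kinetic deprotonation at the alpha' carbon (C3) should give the cross-conjugated enolate, which the N-sulfonyloxaziridine (Davis reagent) hydroxylates on the face opposite the axial C4a methyl group, so that the hydroxyl ends equatorial and (3R), which is also the more stable epimer, as in the hydroxylation of steroidal enones.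

## Compound list

1 | ethyl pyruvate | CCOC(=O)C(C)=O | starting material
2 | 2-[(2E)-but-2-en-1-yl]-4,4,5,5-tetramethyl-1,3,2-dioxaborolane | C/C=C/CB1OC(C)(C)C(C)(C)O1 | starting material
3 | ethyl (2S,3S)-2-hydroxy-2,3-dimethylpent-4-enoate | CCOC(=O)[C@@](C)(O)[C@@H](C)C=C | intermediate
4 | 1-[(2S,3S)-2-hydroxy-3-methylpent-4-en-2-yl]cyclopropan-1-ol | OC1(CC1)[C@@](C)(O)[C@@H](C)C=C | intermediate
5 | (2R)-2-[(2S)-but-3-en-2-yl]-2-methylcyclobutan-1-one | O=C1CC[C@]1(C)[C@@H](C)C=C | intermediate
6 | (2R)-2-methyl-2-[(1R)-1-(1,2,4-trioxolan-3-yl)ethyl]cyclobutan-1-one (secondary ozonide, trioxolane carbon undefined) | O=C1CC[C@]1(C)[C@@H](C)C2OCOO2 | intermediate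
7 | (2R)-2-[(1R)-1-methyl-2-oxocyclobutyl]propanal | O=C1CC[C@]1(C)[C@@H](C)C=O | intermediate
8 | 1,4-bis(trimethylsilyl)buta-1,3-diyne | C[Si](C)(C)C#CC#C[Si](C)(C)C | starting material
9 | lithium 4-(trimethylsilyl)buta-1,3-diyn-1-ide | [Li+].[C-]#CC#C[Si](C)(C)C | intermediate
10 | buta-1,3-diyn-1-yl(trimethyl)silane | C#CC#C[Si](C)(C)C | intermediate
11 | methyl[4-(trimethylsilyl)buta-1,3-diyn-1-yl]zinc | C[Zn]C#CC#C[Si](C)(C)C | intermediate
12 | (2R)-2-[(2R,3R)-3-hydroxy-7-(trimethylsilyl)hepta-4,6-diyn-2-yl]-2-methylcyclobutan-1-one | O=C1CC[C@]1(C)[C@@H](C)[C@@H](O)C#CC#C[Si](C)(C)C | intermediate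
13 | (2R)-2-[(2R,3S,4Z)-3-hydroxy-7-(trimethylsilyl)hept-4-en-6-yn-2-yl]-2-methylcyclobutan-1-one | O=C1CC[C@]1(C)[C@@H](C)[C@@H](O)/C=C\C#C[Si](C)(C)C | intermediate
14 | (2R)-2-[(2R,3S,4Z)-3-hydroxyhept-4-en-6-yn-2-yl]-2-methylcyclobutan-1-one | O=C1CC[C@]1(C)[C@@H](C)[C@@H](O)/C=C\C#C | intermediate
15 | (2R)-2-methyl-2-[(2R,3S,4Z)-3-(triethylsilyloxy)hept-4-en-6-yn-2-yl]cyclobutan-1-one | O=C1CC[C@]1(C)[C@@H](C)[C@@H](O[Si](CC)(CC)CC)/C=C\C#C | intermediate
16 | (4aR,5R,6S)-4a,5-dimethyl-6-(triethylsilyloxy)-4,4a,5,6-tetrahydronaphthalen-2(3H)-one | CC[Si](CC)(CC)O[C@H]1C=CC2=CC(=O)CC[C@]2(C)[C@H]1C | intermediate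
17 | (4aR,5R,6S)-6-hydroxy-4a,5-dimethyl-4,4a,5,6-tetrahydronaphthalen-2(3H)-one | O[C@H]1C=CC2=CC(=O)CC[C@]2(C)[C@H]1C | intermediate
18 | (2S)-2-hydroxy-2-methylbutanoic acid | CC[C@](C)(O)C(=O)O | starting material
19 | (2S)-2-methylbutane-1,2-diol | CC[C@](C)(O)CO | intermediate
20 | (2S)-2-hydroxy-2-methylbutanal | CC[C@](C)(O)C=O | intermediate
21 | ethyl (2E)-4-(diethoxyphosphoryl)but-2-enoate | CCOC(=O)/C=C/CP(=O)(OCC)OCC | starting material
22 | ethyl (2E,4E,6S)-6-hydroxy-6-methylocta-2,4-dienoate | CC[C@](C)(O)/C=C/C=C/C(=O)OCC | intermediate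
23 | (2E,4E,6S)-6-hydroxy-6-methylocta-2,4-dienoic acid | CC[C@](C)(O)/C=C/C=C/C(=O)O | intermediate
24 | (2E,4E,6S)-6-hydroxy-6-methylocta-2,4-dienoic 2,4,6-trichlorobenzoic anhydride | CC[C@](C)(O)/C=C/C=C/C(=O)OC(=O)c1c(Cl)cc(Cl)cc1Cl | intermediate
25 | (1R,2S,8aR)-1,8a-dimethyl-6-oxo-1,2,6,7,8,8a-hexahydronaphthalen-2-yl (2E,4E,6S)-6-hydroxy-6-methylocta-2,4-dienoate | CC[C@](C)(O)/C=C/C=C/C(=O)O[C@H]1C=CC2=CC(=O)CC[C@]2(C)[C@H]1C | intermediate
26 | dipotassium enolate-alkoxide of 25 (C2 enolate towards C3, side-chain alkoxide) | [K+].[K+].CC[C@](C)([O-])/C=C/C=C/C(=O)O[C@H]1C=CC2=CC([O-])=CC[C@]2(C)[C@H]1C | intermediate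
27 | (1R,2S,7R,8aR)-7-hydroxy-1,8a-dimethyl-6-oxo-1,2,6,7,8,8a-hexahydronaphthalen-2-yl (2E,4E,6S)-6-hydroxy-6-methylocta-2,4-dienoate | CC[C@](C)(O)/C=C/C=C/C(=O)O[C@H]1C=CC2=CC(=O)[C@H](O)C[C@]2(C)[C@H]1C | target

## Step count and risks

Total step count: 17. Longest linear sequence: 12 steps (steps 1–4, 6–11, 16 and 17, from ethyl pyruvate).

Steps most likely to fail:

Step 10. Oxidative addition into the hindered acyl–C(quaternary) bond may lose to decarbonylation of the acyl–rhodium species, and the free terminal alkyne may be consumed by metal-mediated oligomerisation. The fallback sets out from 13 and moves to the internal silyl alkyne, the substrate class with the closest precedent and no acidic C–H. Silylation (TESCl, imidazole) would give (2R)-2-methyl-2-[(2R,3S,4Z)-3-(triethylsilyloxy)-7-(trimethylsilyl)hept-4-en-6-yn-2-yl]cyclobutan-1-one F1. The rhodium-catalysed carboacylation of F1 should give (4aR,5R,6S)-4a,5-dimethyl-6-(triethylsilyloxy)-1-(trimethylsilyl)-4,4a,5,6-tetrahydronaphthalen-2(3H)-one F2. TsOH·H2O in wet MeCN would then remove the vinylic silyl group by ipso protonation together with the silyl ether, and the route is rejoined at 17.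

Step 1. Crotyl transfer to an unsymmetrical ketone may show poor or reversed simple diastereoselection (which ketone substituent sits axial in the chair) and incomplete facial control. The fallback sets out from 1 and replaces the closed-chair addition by an open, catalyst-controlled aldol. Mukaiyama addition of (Z)-1-(tert-butylsulfanyl)-1-(trimethylsilyloxy)prop-1-ene under Sn(OTf)2 and a chiral bis(oxazoline), an anti-selective pyruvate aldol, would give ethyl (2S,3R)-4-(tert-butylsulfanyl)-2-hydroxy-2,3-dimethyl-4-oxobutanoate F3. Fukuyama reduction (Et3SiH, Pd/C) would give ethyl (2S,3R)-2-hydroxy-2,3-dimethyl-4-oxobutanoate F4. Wittig methylenation (Ph3P=CH2, THF, −78 to 0 °C) comes back to the route at 3.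

Step 17. Deprotonation of the fully assembled ester may lose site selectivity (vinylogous enolisation towards C6, attack on the dienoate), and the enolate may add to the sulfonimine by-product. The fallback sets out from 16 and hydroxylates before the ester is in place:
- The same enolate hydroxylation would give (3R,4aR,5R,6S)-3-hydroxy-4a,5-dimethyl-6-(triethylsilyloxy)-4,4a,5,6-tetrahydronaphthalen-2(3H)-one F5.
- TBSOTf and 2,6-lutidine would give (3R,4aR,5R,6S)-3-[(tert-butyldimethylsilyl)oxy]-4a,5-dimethyl-6-(triethylsilyloxy)-4,4a,5,6-tetrahydronaphthalen-2(3H)-one F6.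
- PPTS in MeOH would cleave only the triethylsilyl ether to give (3R,4aR,5R,6S)-3-[(tert-butyldimethylsilyl)oxy]-6-hydroxy-4a,5-dimethyl-4,4a,5,6-tetrahydronaphthalen-2(3H)-one F7.
- Yamaguchi esterification with 23 would give (1R,2S,7R,8aR)-7-[(tert-butyldimethylsilyl)oxy]-1,8a-dimethyl-6-oxo-1,2,6,7,8,8a-hexahydronaphthalen-2-yl (2E,4E,6S)-6-hydroxy-6-methylocta-2,4-dienoate F8.
- HF·pyridine then comes back to the route at 27.

Further compounds
F1 | step 10 | (2R)-2-methyl-2-[(2R,3S,4Z)-3-(triethylsilyloxy)-7-(trimethylsilyl)hept-4-en-6-yn-2-yl]cyclobutan-1-one | O=C1CC[C@]1(C)[C@@H](C)[C@@H](O[Si](CC)(CC)CC)/C=C\C#C[Si](C)(C)C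
F2 | step 10 | (4aR,5R,6S)-4a,5-dimethyl-6-(triethylsilyloxy)-1-(trimethylsilyl)-4,4a,5,6-tetrahydronaphthalen-2(3H)-one | CC[Si](CC)(CC)O[C@H]1C=CC2=C([Si](C)(C)C)C(=O)CC[C@]2(C)[C@H]1C
F3 | step 1 | ethyl (2S,3R)-4-(tert-butylsulfanyl)-2-hydroxy-2,3-dimethyl-4-oxobutanoate | CCOC(=O)[C@@](C)(O)[C@@H](C)C(=O)SC(C)(C)C
F4 | step 1 | ethyl (2S,3R)-2-hydroxy-2,3-dimethyl-4-oxobutanoate | CCOC(=O)[C@@](C)(O)[C@@H](C)C=O
F5 | step 17 | (3R,4aR,5R,6S)-3-hydroxy-4a,5-dimethyl-6-(triethylsilyloxy)-4,4a,5,6-tetrahydronaphthalen-2(3H)-one | CC[Si](CC)(CC)O[C@H]1C=CC2=CC(=O)[C@H](O)C[C@]2(C)[C@H]1C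
F6 | step 17 | (3R,4aR,5R,6S)-3-[(tert-butyldimethylsilyl)oxy]-4a,5-dimethyl-6-(triethylsilyloxy)-4,4a,5,6-tetrahydronaphthalen-2(3H)-one | CC[Si](CC)(CC)O[C@H]1C=CC2=CC(=O)[C@H](O[Si](C)(C)C(C)(C)C)C[C@]2(C)[C@H]1C
F7 | step 17 | (3R,4aR,5R,6S)-3-[(tert-butyldimethylsilyl)oxy]-6-hydroxy-4a,5-dimethyl-4,4a,5,6-tetrahydronaphthalen-2(3H)-one | O[C@H]1C=CC2=CC(=O)[C@H](O[Si](C)(C)C(C)(C)C)C[C@]2(C)[C@H]1C
F8 | step 17 | (1R,2S,7R,8aR)-7-[(tert-butyldimethylsilyl)oxy]-1,8a-dimethyl-6-oxo-1,2,6,7,8,8a-hexahydronaphthalen-2-yl (2E,4E,6S)-6-hydroxy-6-methylocta-2,4-dienoate | CC[C@](C)(O)/C=C/C=C/C(=O)O[C@H]1C=CC2=CC(=O)[C@H](O[Si](C)(C)C(C)(C)C)C[C@]2(C)[C@H]1C
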